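Remark: ring A is numbered as a 2H-chromene (O1, C2 to C4, C4a, C5 to C8, C8a) and ring B as C1′ to C6′ with the chain on C1′; 7-hydroxychroman-2-one (2) is made in step 1 from a cheap coumarin in case it cannot be bought.

## Analysis of the target

Kazinol K (24) is a 1,3-diarylpropane. Ring A is a 2,2-dimethyl-2H-chromene whose benzene ring is substituted at every position but C7: the pyran oxygen on C8a, a hydroxyl on C8, the propane chain on C6, a prenyl group on C5 and the pyran carbon C4 on C4a. Ring B is a resorcinol (hydroxyls on C2′ and C4′) with the chain on C1′ and a 1,1-dimethylallyl group, a quaternary benzylic carbon, on C5′. There is no stereocentre, so every problem is one of regiochemistry and chemoselectivity. The molecule holds three C=C bonds of three kinds (chromene C3=C4, a trisubstituted prenyl alkene, a monosubstituted vinyl group). This rules out catalytic hydrogenation late in the route, strong acid (phenol-to-alkene cyclisations) and hot strong base (allyl-to-propenyl migration). Both rings are electron-rich phenols that oxidise easily. The hard parts are the run of substituents O, O, C, C, C around ring A, the tert-allyl group next to a phenol on ring B, and a saturated three-carbon link that must be made without reducing anything afterwards. The strategy rests on one feature: the C8 hydroxyl next to the ether oxygen on C8a, together with the C3=C4 double bond, is an isomer of a C8,C8a ortho-quinone that carries a prenyl group on C4a. The chromenol therefore maps back onto the 2,3-diprenylphenol 20 plus one oxygen atom.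

## Retrosynthetic reasoning

24 from 23. The last step only removes the two acetal protecting groups on the ring B oxygens. They are needed because a free resorcinol would be oxidised faster than the ring A phenol in the key step. Acetals were chosen because they can be put on by phenoxide alkylation in the presence of a free primary alcohol and survive hydride, organozinc and palladium chemistry.

23 from 20. Two bonds are cut together, C8–O and O1–C2. Backwards, the pyran opens by a retro-oxa-6π reaction to the ortho-quinone methide 22, which is a tautomer of the ortho-quinone 21, and 21 is the phenol 20 plus one oxygen on its only free ortho carbon. The cut is made here because it removes the second oxygen of ring A and the whole pyran ring in one move. What is left is a phenol in which both prenyl groups are ordinary C-prenyl groups. The forward reaction has to deliver oxygen to C8 only, move one hydrogen from the C4a prenyl CH2, and close the ring.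

20 from 19, and 19 from 17 and 11. The phenol is unmasked from its diethylcarbamate 19. The chain is cut at the C6–CH2 bond, an aryl–alkyl bond, giving the aryl chloride 17 and the primary iodide 11 (as its zinc reagent 18). Cutting here, and not inside the chain by carbonyl condensation, means that no enone, benzylic ketone or chain alkene ever exists. Such groups would have to be reduced in the presence of a vinyl group and two prenyl groups. The forward reaction is a single sp3–sp2 cross-coupling.

17 from 16, 13 and 12. The two prenyl groups of ring A are put on one after the other. The C3 prenyl group replaces bromine (16 to 17), and the chlorine is kept for the chain. The C2 prenyl group is put between the oxygen and the bromine of 13 by deprotonation, with prenyl bromide 3 as the electrophile. That hydrogen is the only one flanked by both a carbamate and a halogen, so the position is fixed by acidity. A sigmatropic shift from oxygen would have two ortho carbons to choose from, which is why it is not used here. The carbamate 13 comes from the commercial phenol 12.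

11 from 10, 9 and 6. The iodide comes from the alcohol 10, and 10 from the phenol 9 by protection. The tert-allyl group of 9 is cut back to the prenyl ether 6 by a retro-Claisen step. In the forward direction the para carbon is blocked by the chain, and C3′ sits between two oxygen substituents, so the shift goes to C5′.

6 from 5, 4, 2 and 1. The resorcinol unit with its three-carbon chain is a ring-opened dihydrocoumarin. In lactone 2 one oxygen is tied up in the ring, so the other can be prenylated without any selectivity question (4). Hydride opening (5) then gives the chain at the alcohol level and frees the second oxygen for its acetal (6). Lactone 2 is the hydrogenation product of the coumarin 1.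

## Alternatives that were turned down

Alternative 1: The tert-allyl group is cut back to an acetyl group on C5′. The C4′ tert-butyl carbonate A2 is treated with a methyl Grignard reagent. The alkoxide takes over the carbonate and expels it to give the dimethyl ortho-quinone methide A3, and a vinyl Grignard reagent adds to the methide carbon to give A1 with a free C4′ phenol. In its favour, the quaternary carbon is built from a cheap acyl handle whose position is certain, with no 190 °C rearrangement and no question of which ortho carbon is attacked. On that point it is stronger than the chosen route. Against it, A3 carries two methyl groups on the methide carbon and can lose a proton from one of them to give an isopropenylphenol, while the wanted addition must form a quaternary centre between an aryl ring and two methyls. The cascade would also be run as the last carbon–carbon bond formation on a compound that already contains the complete chromenol, which this alternative does nothing to build, and two acetals still have to come off A1. The chosen strategy settles the tert-allyl group early on simple material and spends its key step on ring A, where the target is hardest.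

Alternative 2: Ring A is built from a four-membered ring. Thermolysis of the 4-alkenyl-4-alkoxycyclobutenone A5 opens it to a dienylketene, and 6π closure forms the C5–C6 bond and gives the phenol A4 with oxygen on C8a, C8 and C5. In its favour, all oxygen positions are fixed by construction, no electron-rich phenol has to be oxidised next to alkenes, and the tautomer question of the chosen key step does not arise. Against it, A4 is far from 24. C5 carries a hydroxyl where the target has a prenyl carbon, C4a is unsubstituted, and O1 is a methyl ether that must be cleaved in the presence of three acetals before a pyran can be annulated. At least five further steps follow (sulfonate formation, prenyl coupling, demethylation, propargylation, cyclisation), and the demethylation has no selective solution. The chosen key step is one deprotection away from 24.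

Alternative 3: Ring B is assembled around the chain. Heating the 2,4-disubstituted cyclobutenone A7 with the silyloxyalkyne A8 gives a vinylketene, then a [2+2] adduct, a dienylketene and, after 6π closure, the resorcinol A6 as its C2′ silyl ether with a free C4′ phenol. In its favour, the placement of chain and tert-allyl group on ring B is exact, the conditions are neutral, and A6 is one fluoride treatment from 24. In convergence and in the final deprotection it is stronger than the chosen route. Against it, the vinylketene from A7 has the vinyl group of the tert-allyl substituent three atoms from the ketene, the ideal distance for an intramolecular ketene–alkene [2+2] reaction, which competes with the bimolecular reaction with A8. In addition, A7 must be made with the finished, oxidation-prone chromenol of ring A already attached, so the difficulty of ring A is only moved into the precursor. The chosen strategy builds ring B by three classical steps and uses its one uncertain step to create the chromenol.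

Key step: step 13

## Route

Step 1
Reactants: 1 umbelliferone (7-hydroxy-2H-chromen-2-one)
Product: 2 7-hydroxychroman-2-one
Conditions: H2 (1 atm), 10% Pd/C, AcOH, rt
Reagents that add atoms: none
Why: Heterogeneous hydrogenation of the conjugated, electron-poor C3=C4 bond of the coumarin; the benzene ring and the lactone are not reduced, and the step comes before any prenyl group exists.

Step 2
Reactants: 2 7-hydroxychroman-2-one; 3 1-bromo-3-methylbut-2-ene (prenyl bromide)
Product: 4 7-[(3-methylbut-2-en-1-yl)oxy]chroman-2-one
Conditions: K2CO3, acetone, rt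
Reagents that add atoms: none
Why: Williamson ether synthesis; the lactone ties up the second resorcinol oxygen, so only the C7 hydroxyl (the future C4′ oxygen) can be alkylated.

Step 3
Reactants: 4 7-[(3-methylbut-2-en-1-yl)oxy]chroman-2-one
Product: 5 2-(3-hydroxypropyl)-5-[(3-methylbut-2-en-1-yl)oxy]phenol
Conditions: LiAlH4, THF, 0 °C to rt
Reagents that add atoms: none
Why: Hydride reduction of the aryl ester (lactone) to a primary alcohol and a phenol; allyl aryl ethers and isolated alkenes are inert, and the three-carbon chain of the target is now in place.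

Step 4
Reactants: 5 2-(3-hydroxypropyl)-5-[(3-methylbut-2-en-1-yl)oxy]phenol
Product: 6 3-{2-(methoxymethoxy)-4-[(3-methylbut-2-en-1-yl)oxy]phenyl}propan-1-ol
Conditions: MOMCl (1.1 equiv), K2CO3, acetone, 0 °C to rt
Reagents that add atoms: chloromethyl methyl ether, COCCl
Why: Phenoxide alkylation; carbonate deprotonates only the phenol (pKa about 10 against about 16 for the alcohol), so the acetal goes on the C2′ oxygen alone, and an alkyl-type ether there is wanted for the regiochemistry of step 5.

Step 5
Reactants: 6 3-{2-(methoxymethoxy)-4-[(3-methylbut-2-en-1-yl)oxy]phenyl}propan-1-ol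
Product: 9 3-[4-hydroxy-2-(methoxymethoxy)-5-(2-methylbut-3-en-2-yl)phenyl]propan-1-ol, via ether acetate 7 (not isolated), via rearranged diacetate 8 (not isolated)
Conditions: Ac2O, NaOAc, N,N-diethylaniline, 190 °C; then K2CO3, MeOH, rt
Reagents that add atoms: none
Why: Aromatic Claisen rearrangement of an aryl prenyl ether ([3,3]-sigmatropic shift, then enolisation) run with in situ acetylation; the para carbon C1′ is blocked, C3′ lies between two oxygen substituents and the meta alkoxy group favours the far ortho carbon, so the dimethyl-substituted terminus bonds to C5′. Acetylation of the phenol as it forms suppresses the abnormal Claisen rearrangement and closure to a dihydrobenzofuran, and methanolysis then frees both hydroxyls.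

Step 6
Reactants: 9 3-[4-hydroxy-2-(methoxymethoxy)-5-(2-methylbut-3-en-2-yl)phenyl]propan-1-ol
Product: 10 3-[2,4-bis(methoxymethoxy)-5-(2-methylbut-3-en-2-yl)phenyl]propan-1-ol
Conditions: MOMCl (1.1 equiv), Cs2CO3, DMF, 0 °C to rt
Reagents that add atoms: chloromethyl methyl ether, COCCl
Why: Phenoxide alkylation, again selective for the phenol over the primary alcohol; the small electrophile reaches the oxygen next to the quaternary carbon.

Step 7
Reactants: 10 3-[2,4-bis(methoxymethoxy)-5-(2-methylbut-3-en-2-yl)phenyl]propan-1-ol
Product: 11 1-(3-iodopropyl)-2,4-bis(methoxymethoxy)-5-(2-methylbut-3-en-2-yl)benzene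
Conditions: I2, PPh3, imidazole, CH2Cl2, 0 °C to rt
Reagents that add atoms: iodine, II
Why: Appel-type iodination (alkoxyphosphonium formation, then SN2 by iodide) of the primary alcohol under buffered conditions that leave the acetals and the alkenes alone.

Step 8
Reactants: 12 3-bromo-4-chlorophenol
Product: 13 3-bromo-4-chlorophenyl N,N-diethylcarbamate
Conditions: ClCONEt2, K2CO3, MeCN, reflux
Reagents that add atoms: N,N-diethylcarbamoyl chloride, CCN(CC)C(Cl)=O
Why: O-carbamoylation of the phenoxide; the carbamate directs the metalation of step 9, survives tin, zinc and palladium reagents, and is later removed by hydride without acid, so it is orthogonal to the acetals of ring B.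

Step 9
Reactants: 13 3-bromo-4-chlorophenyl N,N-diethylcarbamate; 3 1-bromo-3-methylbut-2-ene (prenyl bromide)
Product: 16 3-bromo-4-chloro-2-(3-methylbut-2-en-1-yl)phenyl N,N-diethylcarbamate, via aryllithium 14 (not isolated), via arylcopper 15 (not isolated)
Conditions: LiN(i-Pr)2, THF, −78 °C; CuBr·SMe2, −78 °C; then 3, −78 to 0 °C
Reagents that add atoms: none
Why: Directed ortho-metalation; C2–H is the only hydrogen flanked by both the carbamate and bromine and is removed by the amide base without halogen–metal exchange. Transmetalation to copper at −78 °C forestalls loss of LiBr (aryne) and the anionic Fries shift, and the arylcopper attacks the unhindered CH2 end of the allyl bromide (SN2 allylation) to give the linear prenyl group.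

Step 10
Reactants: 16 3-bromo-4-chloro-2-(3-methylbut-2-en-1-yl)phenyl N,N-diethylcarbamate
Product: 17 4-chloro-2,3-bis(3-methylbut-2-en-1-yl)phenyl N,N-diethylcarbamate
Conditions: Bu3SnCH2CH=CMe2, Pd(PPh3)4 (5 mol%), DMF, 100 °C
Reagents that add atoms: tributyl(3-methylbut-2-en-1-yl)stannane, CCCC[Sn](CCCC)(CCCC)CC=C(C)C
Why: Stille coupling; zerovalent palladium inserts into C–Br far faster than into C–Cl, and reductive elimination from the allyl complex of this hindered aryl group takes place at the less substituted allyl terminus, so the second prenyl group is linear and the chloride is kept for the chain.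

Step 11
Reactants: 11 1-(3-iodopropyl)-2,4-bis(methoxymethoxy)-5-(2-methylbut-3-en-2-yl)benzene; 17 4-chloro-2,3-bis(3-methylbut-2-en-1-yl)phenyl N,N-diethylcarbamate
Product: 19 4-{3-[2,4-bis(methoxymethoxy)-5-(2-methylbut-3-en-2-yl)phenyl]propyl}-2,3-bis(3-methylbut-2-en-1-yl)phenyl N,N-diethylcarbamate, via alkylzinc iodide 18 (not isolated)
Conditions: 11, Zn dust, LiCl, THF, 40 °C; then 17, (IPr)PdCl2(3-chloropyridine) (2 mol%; IPr = 1,3-bis(2,6-diisopropylphenyl)imidazol-2-ylidene), THF/NMP, 60 °C
Reagents that add atoms: none
Why: Negishi coupling (sp3–sp2); zinc inserts into the primary C–I bond without touching the alkenes, and the carbene-ligated palladium catalyst adds to the electron-rich, ortho-substituted aryl chloride and transfers the primary alkyl group faster than β-hydride elimination. No alkene or carbonyl is created in the chain, so nothing has to be reduced afterwards.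

Step 12
Reactants: 19 4-{3-[2,4-bis(methoxymethoxy)-5-(2-methylbut-3-en-2-yl)phenyl]propyl}-2,3-bis(3-methylbut-2-en-1-yl)phenyl N,N-diethylcarbamate
Product: 20 4-{3-[2,4-bis(methoxymethoxy)-5-(2-methylbut-3-en-2-yl)phenyl]propyl}-2,3-bis(3-methylbut-2-en-1-yl)phenol
Conditions: LiAlH4 (excess), THF, 0 °C to reflux; Rochelle salt work-up
Reagents that add atoms: none
Why: Hydride cleavage of the aryl carbamate (addition to the carbonyl, loss of the phenoxide, reduction of the formamide to the N-methylamine); acetals and isolated alkenes do not react, so only the ring A phenol is set free.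

Step 13
Reactants: 20 4-{3-[2,4-bis(methoxymethoxy)-5-(2-methylbut-3-en-2-yl)phenyl]propyl}-2,3-bis(3-methylbut-2-en-1-yl)phenol
Product: 23 6-{3-[2,4-bis(methoxymethoxy)-5-(2-methylbut-3-en-2-yl)phenyl]propyl}-2,2-dimethyl-5-(3-methylbut-2-en-1-yl)-2H-chromen-8-ol (Kazinol K 2′,4′-bis(methoxymethyl) ether), via ortho-quinone 21 (not isolated), via ortho-quinone methide 22 (not isolated)
Conditions: IBX (1.1 equiv), DMF, 0 °C to rt; then Et3N (3 equiv), rt, argon, dark
Reagents that add atoms: 2-iodoxybenzoic acid (IBX), O=C1OI(=O)(O)c2ccccc12
Why: Proposed new method: the phenol 20 exchanges a ligand on pentavalent iodine, the iodine-bound oxygen is passed intramolecularly to the only unsubstituted ortho carbon (C8; the para carbon C6 carries the chain), and collapse of the trivalent iodine catecholate to monovalent iodine leaves the ortho-quinone 21; the closest known reactions are the IBX ortho-oxygenation of phenols to ortho-quinones and the amine-promoted isomerisation of prenyl-para-quinones to chromenols, and running the ortho-quinone version of the second in the same flask as the first is the new element. Triethylamine then removes a hydrogen from the CH2 of the C4a prenyl group, which is allylic and doubly vinylogous to the C8 carbonyl (through C4a=C5 and C6=C7), and protonation on the C8 oxygen gives the hydroxy ortho-quinone methide 22, in which C8a=O, C4a=C4 and C3=C2 form a 1-oxatriene. Thermal disrotatory oxa-6π electrocyclisation joins O1 to C2, closes the six-membered pyran and restores the benzene ring, which makes this branch irreversible. No stereocentre is formed. The step needs oxygen at C8 and not at C4a (secured by the free C–H at C8 against the substituted C4a), closure through the C4a prenyl group and not the C5 one (only C4a is bonded to a carbonyl carbon), and inertness of ring B and of the alkenes (ring B has no free hydroxyl to bind iodine, and IBX does not attack isolated alkenes at room temperature). The CH2 groups of the C5 prenyl group and of the C6 chain are also vinylogously acidic, but their tautomers are para-quinone methides that cannot cyclise and can return to 21. A weak amine, room temperature and a medium without added nucleophiles are chosen so that these tautomers revert and are not drained by a second proton shift to alkenyl catechols.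

Step 14
Reactants: 23 6-{3-[2,4-bis(methoxymethoxy)-5-(2-methylbut-3-en-2-yl)phenyl]propyl}-2,2-dimethyl-5-(3-methylbut-2-en-1-yl)-2H-chromen-8-ol
Product: 24 Kazinol K, 4-{3-[8-hydroxy-2,2-dimethyl-5-(3-methylbut-2-en-1-yl)-2H-chromen-6-yl]propyl}-6-(2-methylbut-3-en-2-yl)benzene-1,3-diol
Conditions: aq. HCl (3 M), MeOH, rt
Reagents that add atoms: none
Why: Acid-catalysed transacetalisation of the two aryl methoxymethyl ethers to methanol; dilute acid at room temperature is used because the tert-allyl group next to the C4′ phenol, the prenyl group and the chromene double bond would cyclise or add methanol under stronger acid.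

## Compound list

1 | umbelliferone (7-hydroxy-2H-chromen-2-one) | O=c1ccc2ccc(O)cc2o1 | starting material
2 | 7-hydroxychroman-2-one | O=C1CCc2ccc(O)cc2O1 | intermediate
3 | 1-bromo-3-methylbut-2-ene (prenyl bromide) | CC(C)=CCBr | starting material
4 | 7-[(3-methylbut-2-en-1-yl)oxy]chroman-2-one | O=C1CCc2ccc(OCC=C(C)C)cc2O1 | intermediate
5 | 2-(3-hydroxypropyl)-5-[(3-methylbut-2-en-1-yl)oxy]phenol | OCCCc1ccc(OCC=C(C)C)cc1O | intermediate
6 | 3-{2-(methoxymethoxy)-4-[(3-methylbut-2-en-1-yl)oxy]phenyl}propan-1-ol | OCCCc1ccc(OCC=C(C)C)cc1OCOC | intermediate
7 | 3-{2-(methoxymethoxy)-4-[(3-methylbut-2-en-1-yl)oxy]phenyl}propyl acetate | CC(=O)OCCCc1ccc(OCC=C(C)C)cc1OCOC | intermediate (not isolated)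
8 | 3-[4-acetoxy-2-(methoxymethoxy)-5-(2-methylbut-3-en-2-yl)phenyl]propyl acetate | CC(=O)OCCCc1cc(C(C)(C)C=C)c(OC(C)=O)cc1OCOC | intermediate (not isolated)
9 | 3-[4-hydroxy-2-(methoxymethoxy)-5-(2-methylbut-3-en-2-yl)phenyl]propan-1-ol | OCCCc1cc(C(C)(C)C=C)c(O)cc1OCOC | intermediate
10 | 3-[2,4-bis(methoxymethoxy)-5-(2-methylbut-3-en-2-yl)phenyl]propan-1-ol | OCCCc1cc(C(C)(C)C=C)c(OCOC)cc1OCOC | intermediate
11 | 1-(3-iodopropyl)-2,4-bis(methoxymethoxy)-5-(2-methylbut-3-en-2-yl)benzene | ICCCc1cc(C(C)(C)C=C)c(OCOC)cc1OCOC | intermediate
12 | 3-bromo-4-chlorophenol | Oc1ccc(Cl)c(Br)c1 | starting material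
13 | 3-bromo-4-chlorophenyl N,N-diethylcarbamate | CCN(CC)C(=O)Oc1ccc(Cl)c(Br)c1 | intermediate
14 | [2-bromo-3-chloro-6-(diethylcarbamoyloxy)phenyl]lithium | CCN(CC)C(=O)Oc1ccc(Cl)c(Br)c1[Li] | intermediate (not isolated)
15 | [2-bromo-3-chloro-6-(diethylcarbamoyloxy)phenyl]copper | CCN(CC)C(=O)Oc1ccc(Cl)c(Br)c1[Cu] | intermediate (not isolated)
16 | 3-bromo-4-chloro-2-(3-methylbut-2-en-1-yl)phenyl N,N-diethylcarbamate | CCN(CC)C(=O)Oc1ccc(Cl)c(Br)c1CC=C(C)C | intermediate
17 | 4-chloro-2,3-bis(3-methylbut-2-en-1-yl)phenyl N,N-diethylcarbamate | CCN(CC)C(=O)Oc1ccc(Cl)c(CC=C(C)C)c1CC=C(C)C | intermediate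
18 | {3-[2,4-bis(methoxymethoxy)-5-(2-methylbut-3-en-2-yl)phenyl]propyl}zinc iodide | I[Zn]CCCc1cc(C(C)(C)C=C)c(OCOC)cc1OCOC | intermediate (not isolated)
19 | 4-{3-[2,4-bis(methoxymethoxy)-5-(2-methylbut-3-en-2-yl)phenyl]propyl}-2,3-bis(3-methylbut-2-en-1-yl)phenyl N,N-diethylcarbamate | CCN(CC)C(=O)Oc1ccc(CCCc2cc(C(C)(C)C=C)c(OCOC)cc2OCOC)c(CC=C(C)C)c1CC=C(C)C | intermediate
20 | 4-{3-[2,4-bis(methoxymethoxy)-5-(2-methylbut-3-en-2-yl)phenyl]propyl}-2,3-bis(3-methylbut-2-en-1-yl)phenol | CC(C)=CCc1c(O)ccc(CCCc2cc(C(C)(C)C=C)c(OCOC)cc2OCOC)c1CC=C(C)C | intermediate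
21 | 5-{3-[2,4-bis(methoxymethoxy)-5-(2-methylbut-3-en-2-yl)phenyl]propyl}-3,4-bis(3-methylbut-2-en-1-yl)cyclohexa-3,5-diene-1,2-dione | CC(C)=CCC1=C(CC=C(C)C)C(CCCc2cc(C(C)(C)C=C)c(OCOC)cc2OCOC)=CC(=O)C1=O | intermediate (not isolated)
22 | 4-{3-[2,4-bis(methoxymethoxy)-5-(2-methylbut-3-en-2-yl)phenyl]propyl}-2-hydroxy-5-(3-methylbut-2-en-1-yl)-6-(3-methylbut-2-en-1-ylidene)cyclohexa-2,4-dien-1-one | CC(C)=CC=C1C(=O)C(O)=CC(CCCc2cc(C(C)(C)C=C)c(OCOC)cc2OCOC)=C1CC=C(C)C | intermediate (not isolated)
23 | 6-{3-[2,4-bis(methoxymethoxy)-5-(2-methylbut-3-en-2-yl)phenyl]propyl}-2,2-dimethyl-5-(3-methylbut-2-en-1-yl)-2H-chromen-8-ol | C=CC(C)(C)c1cc(CCCc2cc(O)c3c(c2CC=C(C)C)C=CC(C)(C)O3)c(OCOC)cc1OCOC | intermediate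
24 | Kazinol K | C=CC(C)(C)c1cc(CCCc2cc(O)c3c(c2CC=C(C)C)C=CC(C)(C)O3)c(O)cc1O | target

## Step count and risks

Total: 14 steps. Longest linear sequence: 11 steps (steps 1 to 7, then 11 to 14); the ring A branch (steps 8 to 10) joins at step 11.

Step 13 (key step, the only one that carries the label). The most likely failure is proton loss from the C5 prenyl CH2 or the C6 chain CH2 in place of the C4a prenyl CH2. The resulting para-quinone methides can aromatise by a second proton shift to alkenyl catechols, and the amine can also reduce the ortho-quinone by electron transfer. Both follow from the fact that all three benzylic positions are conjugated to a quinone carbonyl. Fallback by known chemistry, from 20 back to 23: oxidise 20 with IBX and reduce the ortho-quinone in the same flask with aqueous Na2S2O4 to the catechol F1. Silylate the less hindered C8 hydroxyl (TBSCl, imidazole, DMF, 0 °C) to the mono-silyl ether F2. Close the pyran by the established DDQ dehydrogenative cyclisation of ortho-prenylphenols (DDQ, benzene, 80 °C), which abstracts hydride from the allylic-benzylic CH2 next to the free phenol, to give the chromene silyl ether F3. Remove the silyl group with Bu4NF in THF at 0 °C to reach 23.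

Step 5. Likely failures are partial migration to C3′, acetolysis of the aryl acetal in the hot acetylating medium, and loss of the prenyl group by ionisation. The acetal is the only acid-labile group present at 190 °C. Fallback, from 4 back to 10: run the rearrangement one stage earlier on the lactone 4 (Ac2O, NaOAc, N,N-diethylaniline, 190 °C), where no acetal exists and C8 is shielded by the ring oxygen, to give the acetoxy lactone F4. Reduce lactone and acetate together with LiAlH4 to the triol F5. Protect both phenols at once (MOMCl 2.2 equiv, Cs2CO3, DMF) to reach 10.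

Step 11. Oxidative addition into the hindered, electron-rich aryl chloride may be slow, so that the alkylzinc reagent decays by protonation or homocoupling. Fallback, from 11 back to 19: change the nucleophile. Convert 11 into the pinacol boronate F6 (B2pin2, CuI, PPh3, LiOMe, DMF, rt) and then into the potassium trifluoroborate F7 (KHF2, MeOH/H2O). Couple F7 with 17 under aqueous Suzuki–Miyaura conditions for aryl chlorides (Pd(OAc)2, RuPhos, K2CO3, toluene/H2O, 80 °C).

Step 9. The ortho-bromoaryllithium may lose LiBr (aryne formation), or the carbamoyl group may shift to carbon before the copper exchange is complete; some attack at the tertiary end of the allyl bromide is also possible. Fallback, from 13 back to 16: quench the aryllithium at −78 °C with iodine, which is instantaneous, to give the aryl iodide F8. Then couple the prenyl stannane at the C–I bond alone (Pd(PPh3)4, DMF, 50 °C); the C–Br bond stays for step 10.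

Step 14. The C4′ phenol may add to the neighbouring vinyl group, or methanol may add to the prenyl or chromene double bond, before both acetals are gone, because each of these is also acid-catalysed. Fallback, from 23 back to 24: avoid protic acid. Treat 23 with TMSOTf and 2,2′-bipyridyl in CH2Cl2 at 0 °C, which turns aryl methoxymethyl ethers into aryl silyl ethers and silylates the C8 hydroxyl, to give the tris(trimethylsilyl) ether F9. Hydrolyse F9 with K2CO3 in MeOH at 0 °C.

## Further compounds

F1 | step 13 | 5-{3-[2,4-bis(methoxymethoxy)-5-(2-methylbut-3-en-2-yl)phenyl]propyl}-3,4-bis(3-methylbut-2-en-1-yl)benzene-1,2-diol | CC(C)=CCc1c(O)c(O)cc(CCCc2cc(C(C)(C)C=C)c(OCOC)cc2OCOC)c1CC=C(C)C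
F2 | step 13 | 4-{3-[2,4-bis(methoxymethoxy)-5-(2-methylbut-3-en-2-yl)phenyl]propyl}-6-[(tert-butyldimethylsilyl)oxy]-2,3-bis(3-methylbut-2-en-1-yl)phenol | CC(C)=CCc1c(O)c(O[Si](C)(C)C(C)(C)C)cc(CCCc2cc(C(C)(C)C=C)c(OCOC)cc2OCOC)c1CC=C(C)C
F3 | step 13 | 6-{3-[2,4-bis(methoxymethoxy)-5-(2-methylbut-3-en-2-yl)phenyl]propyl}-8-[(tert-butyldimethylsilyl)oxy]-2,2-dimethyl-5-(3-methylbut-2-en-1-yl)-2H-chromene | C=CC(C)(C)c1cc(CCCc2cc(O[Si](C)(C)C(C)(C)C)c3c(c2CC=C(C)C)C=CC(C)(C)O3)c(OCOC)cc1OCOC
F4 | step 5 | 6-(2-methylbut-3-en-2-yl)-2-oxochroman-7-yl acetate | CC(=O)Oc1cc2OC(=O)CCc2cc1C(C)(C)C=C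
F5 | step 5 | 4-(3-hydroxypropyl)-6-(2-methylbut-3-en-2-yl)benzene-1,3-diol | OCCCc1cc(C(C)(C)C=C)c(O)cc1O
F6 | step 11 | 2-{3-[2,4-bis(methoxymethoxy)-5-(2-methylbut-3-en-2-yl)phenyl]propyl}-4,4,5,5-tetramethyl-1,3,2-dioxaborolane | CC1(C)OB(CCCc2cc(C(C)(C)C=C)c(OCOC)cc2OCOC)OC1(C)C
F7 | step 11 | potassium {3-[2,4-bis(methoxymethoxy)-5-(2-methylbut-3-en-2-yl)phenyl]propyl}trifluoroborate | [K+].F[B-](F)(F)CCCc1cc(C(C)(C)C=C)c(OCOC)cc1OCOC
F8 | step 9 | 3-bromo-4-chloro-2-iodophenyl N,N-diethylcarbamate | CCN(CC)C(=O)Oc1ccc(Cl)c(Br)c1I
F9 | step 14 | Kazinol K tris(trimethylsilyl) ether | C=CC(C)(C)c1cc(CCCc2cc(O[Si](C)(C)C)c3c(c2CC=C(C)C)C=CC(C)(C)O3)c(O[Si](C)(C)C)cc1O[Si](C)(C)C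
A1 | alternative 1 | Kazinol K 2′,8-bis(methoxymethyl) ether | C=CC(C)(C)c1cc(CCCc2cc(OCOC)c3c(c2CC=C(C)C)C=CC(C)(C)O3)c(OCOC)cc1O
A2 | alternative 1 | 2-acetyl-5-(methoxymethoxy)-4-{3-[8-(methoxymethoxy)-2,2-dimethyl-5-(3-methylbut-2-en-1-yl)-2H-chromen-6-yl]propyl}phenyl tert-butyl carbonate | CC(=O)c1cc(CCCc2cc(OCOC)c3c(c2CC=C(C)C)C=CC(C)(C)O3)c(OCOC)cc1OC(=O)OC(C)(C)C
A3 | alternative 1 | 3-(methoxymethoxy)-4-{3-[8-(methoxymethoxy)-2,2-dimethyl-5-(3-methylbut-2-en-1-yl)-2H-chromen-6-yl]propyl}-6-(propan-2-ylidene)cyclohexa-2,4-dien-1-one | CC(C)=C1C=C(CCCc2cc(OCOC)c3c(c2CC=C(C)C)C=CC(C)(C)O3)C(OCOC)=CC1=O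
A4 | alternative 2 | 2-{3-[2,4-bis(methoxymethoxy)-5-(2-methylbut-3-en-2-yl)phenyl]propyl}-4-methoxy-5-(methoxymethoxy)phenol | Oc1cc(OC)c(OCOC)cc1CCCc1cc(C(C)(C)C=C)c(OCOC)cc1OCOC
A5 | alternative 2 | 4-{5-[2,4-bis(methoxymethoxy)-5-(2-methylbut-3-en-2-yl)phenyl]pent-1-en-1-yl}-3-methoxy-4-(methoxymethoxy)cyclobut-2-en-1-one | O=C1C=C(OC)C1(OCOC)C=CCCCc1cc(C(C)(C)C=C)c(OCOC)cc1OCOC
A6 | alternative 3 | Kazinol K 2′-O-triisopropylsilyl 8-O-tert-butyldimethylsilyl bis-ether | C=CC(C)(C)c1cc(CCCc2cc(O[Si](C)(C)C(C)(C)C)c3c(c2CC=C(C)C)C=CC(C)(C)O3)c(O[Si](C(C)C)(C(C)C)C(C)C)cc1O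
A7 | alternative 3 | 2-{3-[8-[(tert-butyldimethylsilyl)oxy]-2,2-dimethyl-5-(3-methylbut-2-en-1-yl)-2H-chromen-6-yl]propyl}-4-(2-methylbut-3-en-2-yl)cyclobut-2-en-1-one | O=C1C(CCCc2cc(O[Si](C)(C)C(C)(C)C)c3c(c2CC=C(C)C)C=CC(C)(C)O3)=CC1C(C)(C)C=C
A8 | alternative 3 | (ethynyloxy)triisopropylsilane | C#CO[Si](C(C)C)(C(C)C)C(C)C
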